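Retrosynthesis: after the O6 silyl group is removed, the target is cut at C2'–C3' (B-alkyl Suzuki coupling of a chromene head with a terpene vinyl iodide), at C3=C4 of the pyran ring (ring-closing metathesis) and at O1–C2 (phenoxide alkylation). The tail is cut at C4'–CH3 (carboalumination), C4'–C5' (acetylide alkylation) and C1''–C6' ([3,3] shift).
Enabling feature: C2 of the 2H-pyran ring is a fully substituted carbon on O1. Its ring arm C3=C4 and its chain arm C1'–C2' each count two carbons, so both descend from two identical vinyl groups on one prochiral carbon that also carries CH3 and the aryloxy oxygen.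
Forward order: the benzene and cyclohexene rings are bought. The pyran ring is closed from an achiral triene before any tail alkene is in the molecule, and the vinyl group left over is the handle by which the chain is joined in the penultimate step.
Stereochemistry: C2 (S) comes from catalyst-controlled choice between the enantiotopic vinyl groups. C1'' (S) comes from CBS reduction to an (R)-allylic alcohol and suprafacial Eschenmoser–Claisen transfer. C3'=C4' (E) comes from syn-methylalumination and is retained in iodinolysis and coupling.

Key step: step 6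

Numbering used: chromene O1, C2, C3, C4, C4a, C5–C8, C8a; side chain C1'–C6' counted from C2; C1'' is the cyclohexene carbon that bears the chain.
Assumption: the sense of induction of the molybdenum catalyst on this triene cannot be predicted safely. The two mirror images of the biphenolate complex are equally available, and a test run settles which one gives the (S)-chromene. 2,4,4-Trimethylcyclohex-2-en-1-one is taken as a catalogue chemical.

Step 1
Reactants: 1 2,5-dihydroxybenzaldehyde
Product: 2 2-hydroxy-5-(triisopropylsilyloxy)benzaldehyde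
Conditions: iPr3SiCl (1.05 equiv), imidazole, CH2Cl2, 0 °C to rt
Reagents that add atoms: triisopropylsilyl chloride, CC(C)[Si](Cl)(C(C)C)C(C)C
Why: Silyl ether formation should take only the 5-OH, because the 2-OH is hydrogen-bonded to the aldehyde oxygen and flanked by the formyl group, so one equivalent of the bulky chlorosilane should stop at the mono-ether.

Step 2
Reactants: 2 2-hydroxy-5-(triisopropylsilyloxy)benzaldehyde; 3 diethyl 2-bromo-2-methylmalonate
Product: 4 diethyl 2-[2-formyl-4-(triisopropylsilyloxy)phenoxy]-2-methylmalonate
Conditions: K2CO3 (anhydrous, powdered), DMF, 40 °C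
Reagents that add atoms: none
Why: In this Williamson-type O-alkylation the bromine sits on a tertiary carbon activated by two esters, a class of halide known to be displaced by phenoxides, and the product has no alpha-hydrogen, so under dry conditions it cannot follow the aldol/benzofuran path of simple bromomalonates.

Step 3
Reactants: 4 diethyl 2-[2-formyl-4-(triisopropylsilyloxy)phenoxy]-2-methylmalonate
Product: 5 2-[2-(hydroxymethyl)-4-(triisopropylsilyloxy)phenoxy]-2-methylpropane-1,3-diol
Conditions: LiAlH4, THF, 0 °C; Na2SO4·10H2O quench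
Reagents that add atoms: none
Why: Hydride reduction with LiAlH4 takes both esters and the aldehyde to primary alcohols in one operation, while the aryl triisopropylsilyl ether and the aryl alkyl ether are inert at 0 °C.

Step 4
Reactants: 5 2-[2-(hydroxymethyl)-4-(triisopropylsilyloxy)phenoxy]-2-methylpropane-1,3-diol
Product: 6 2-[2-formyl-4-(triisopropylsilyloxy)phenoxy]-2-methylpropanedial
Conditions: (COCl)2, DMSO, CH2Cl2, −78 °C; Et3N, −78 to −20 °C; cold neutral wash, used crude at once
Reagents that add atoms: none
Why: In the Swern oxidation all three hydroxyl groups are activated at −78 °C before the amine is added, so no hydroxy aldehyde is ever present that could lactolise or lose formaldehyde by retro-aldol cleavage, and the non-enolisable trialdehyde is not exposed to silica.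

Step 5
Reactants: 6 2-[2-formyl-4-(triisopropylsilyloxy)phenoxy]-2-methylpropanedial
Product: 7 triisopropyl{4-[(3-methylpenta-1,4-dien-3-yl)oxy]-3-vinylphenoxy}silane (achiral triene)
Conditions: MePPh3Br, KN(SiMe3)2, THF, 0 °C; 6 added slowly at −78 °C, then to 0 °C; pentane, filtration through basic Al2O3, kept at or below rt
Reagents that add atoms: methyltriphenylphosphonium bromide, C[P+](c1ccccc1)(c1ccccc1)c1ccccc1.[Br-]
Why: In this threefold Wittig methylenation, slow addition of 6 to an excess of lithium-free ylide in the cold favours direct oxaphosphetane formation over retro-Claisen deformylation of the quaternary 1,3-dialdehyde, and the acid-free, cold isolation spares the tertiary bis-allylic aryl ether.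

Step 6
Reactants: 7 triisopropyl{4-[(3-methylpenta-1,4-dien-3-yl)oxy]-3-vinylphenoxy}silane
Product: 8 (S)-2-methyl-2-vinyl-6-(triisopropylsilyloxy)-2H-chromene
Conditions: Mo(=N-2,6-iPr2C6H3)(=CHCMe2Ph)(Biphen) (5 mol %; ligand enantiomer chosen for the (S)-chromene; Biphen = 3,3'-di-tert-butyl-5,5',6,6'-tetramethylbiphenyl-2,2'-diolate), toluene (0.05 M), 22 °C, N2 glovebox, vessel vented to let C2H4 escape, dark
Reagents that add atoms: none
Why: This is an asymmetric ring-closing metathesis by the metallacyclobutane mechanism: the Mo alkylidene first exchanges with the unhindered styrenyl CH=CH2 to give an aryl-substituted alkylidene, this adds [2+2] to one of the two vinyl groups on the carbinyl carbon, and cycloreversion releases 8 and Mo=CH2, which takes up the next molecule of 7 with loss of ethylene. The closest known reactions are the Mo-catalysed desymmetrising ring closures of achiral trienes to five- and six-membered cyclic tertiary allylic ethers and the ordinary ring-closing metathesis of o-vinylaryl allyl ethers to 2H-chromenes. The only ring formed is the six-membered pyran O1–C2–C3=C4–C4a–C8a, closed with the new C3=C4 bond endocyclic, and no other ring size is open because the geminal vinyl groups cannot close on each other and 7 holds no further alkene. C2 becomes stereogenic only because one vinyl group enters the ring and the other stays outside, and which one reacts is decided by the chiral biphenolate pocket, which must tell CH3 from the spectator vinyl group in the diastereomeric metallacyclobutanes, since the substrate has no bias of its own. The step thus needs enantiotopic-group selectivity from the catalyst and site selectivity of initiation from the substrate, and the latter is secured by the fully substituted carbinyl carbon, which slows direct attack on its vinyl groups, speeds cyclisation through the gem-disubstituent effect and keeps the remaining vinyl group of 8 from reacting further. Room temperature, darkness and removal of ethylene guard against aromatic Claisen rearrangement of 7, electrocyclic opening of 8 and reversible ring opening that would erode the enantiomeric purity.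

Step 7
Reactants: 9 2,4,4-trimethylcyclohex-2-en-1-one
Product: 10 (R)-2,4,4-trimethylcyclohex-2-en-1-ol
Conditions: (S)-2-methyl-CBS-oxazaborolidine (0.2 equiv), BH3·SMe2, THF, −20 °C; aqueous work-up
Reagents that add atoms: none
Why: In the Corey–Bakshi–Shibata reduction the ketone binds to the ring boron of the catalyst–BH3 complex with its larger alpha-methylalkenyl flank turned away from the catalyst, so the (S)-oxazaborolidine should deliver hydride 1,2-selectively to the face that gives the (R)-carbinol.

Step 8
Reactants: 10 (R)-2,4,4-trimethylcyclohex-2-en-1-ol; 11 N,N-dimethylacetamide dimethyl acetal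
Product: 13 (S)-N,N-dimethyl-2-(2,6,6-trimethylcyclohex-2-en-1-yl)acetamide, via ketene N,O-acetal 12 (not isolated)
Conditions: xylenes, 140 °C, MeOH distilled off
Reagents that add atoms: none
Why: In the Eschenmoser–Claisen rearrangement, alcohol exchange on 11 and loss of a second methanol give 12, whose [3,3] shift inside the ring can only be suprafacial, so the C1''–C6' bond forms on the face that carried oxygen, the (R) C–O centre is traded for the (S) C–C centre next to the gem-dimethyl carbon, and the double bond moves to its place in the target.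

Step 9
Reactants: 13 (S)-N,N-dimethyl-2-(2,6,6-trimethylcyclohex-2-en-1-yl)acetamide
Product: 14 (S)-2-(2,6,6-trimethylcyclohex-2-en-1-yl)ethanol
Conditions: LiEt3BH, THF, 0 °C to rt; H2O
Reagents that add atoms: none
Why: Reduction of a tertiary amide with LiEt3BH is known to go with C–N cleavage to the primary alcohol, and it touches neither the trisubstituted alkene nor the stereocentre, which lies beta to the carbonyl group.

Step 10
Reactants: 14 (S)-2-(2,6,6-trimethylcyclohex-2-en-1-yl)ethanol
Product: 15 (S)-6-(2-iodoethyl)-1,5,5-trimethylcyclohexene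
Conditions: I2, PPh3, imidazole, CH2Cl2, 0 °C to rt
Reagents that add atoms: iodine, II
Why: In this Appel-type iodination the alcohol is activated as an alkoxyphosphonium salt and displaced by iodide at the primary carbon, two bonds away from the stereocentre.

Step 11
Reactants: 15 (S)-6-(2-iodoethyl)-1,5,5-trimethylcyclohexene; 16 trimethylsilylacetylene
Product: 17 (S)-trimethyl[4-(2,6,6-trimethylcyclohex-2-en-1-yl)but-1-yn-1-yl]silane
Conditions: 16, n-BuLi, THF, −78 °C; then 15, DMPU, −78 °C to rt
Reagents that add atoms: none
Why: This is an SN2 alkylation of a lithium acetylide with a primary iodide, in which DMPU raises the nucleophilicity of the acetylide and the silyl cap rules out proton exchange and double alkylation.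

Step 12
Reactants: 17 (S)-trimethyl[4-(2,6,6-trimethylcyclohex-2-en-1-yl)but-1-yn-1-yl]silane
Product: 18 (S)-6-(but-3-yn-1-yl)-1,5,5-trimethylcyclohexene
Conditions: K2CO3 (cat.), MeOH, rt
Reagents that add atoms: none
Why: Base-catalysed methanolysis (protiodesilylation) cleaves the C(sp)–Si bond selectively, and nothing else in the hydrocarbon responds to methoxide.

Step 13
Reactants: 18 (S)-6-(but-3-yn-1-yl)-1,5,5-trimethylcyclohexene
Product: 20 (S)-6-[(E)-4-iodo-3-methylbut-3-en-1-yl]-1,5,5-trimethylcyclohexene, via alkenyldimethylalane 19 (not isolated)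
Conditions: Me3Al, Cp2ZrCl2 (0.25 equiv), CH2Cl2, 0 °C to rt; then I2, THF, −30 °C
Reagents that add atoms: trimethylaluminium, C[Al](C)C; iodine, II
Why: The zirconium-catalysed Negishi methylalumination adds CH3 and Al syn across the terminal alkyne with aluminium on the terminal carbon, and iodinolysis of the C–Al bond with retention fixes the E geometry, while the trisubstituted ring alkene does not react.

Step 14
Reactants: 8 (S)-2-methyl-2-vinyl-6-(triisopropylsilyloxy)-2H-chromene; 20 (S)-6-[(E)-4-iodo-3-methylbut-3-en-1-yl]-1,5,5-trimethylcyclohexene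
Product: 22 triisopropylsilyl ether of the target, (S)-2-methyl-2-{(E)-4-methyl-6-[(S)-2,6,6-trimethylcyclohex-2-en-1-yl]hex-3-en-1-yl}-6-(triisopropylsilyloxy)-2H-chromene, via B-alkyl-9-BBN borane 21 (not isolated)
Conditions: 8, 9-BBN-H, THF, 0 °C to rt; then aq. K3PO4, 20, PdCl2(dppf) (5 mol %), AsPh3, DMF, rt, degassed, dark
Reagents that add atoms: 9-borabicyclo[3.3.1]nonane, B1C2CCCC1CCC2 (its boron and carbon atoms are held by 21 only)
Why: In this hydroboration/B-alkyl Suzuki–Miyaura sequence 9-BBN-H adds anti-Markovnikov to the monosubstituted vinyl group much faster than to the cis-disubstituted styrenyl C3=C4 bond, and the phosphate-activated primary alkylborane passes its alkyl group to the alkenylpalladium iodide formed from 20 with retention of the E geometry, neither stereocentre being involved.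

Step 15
Reactants: 22 triisopropylsilyl ether of the target
Product: 23 (S)-2-methyl-2-{(E)-4-methyl-6-[(S)-2,6,6-trimethylcyclohex-2-en-1-yl]hex-3-en-1-yl}-2H-chromen-6-ol (target)
Conditions: Bu4NF, AcOH (equimolar), THF, 0 °C, argon, dark
Reagents that add atoms: none
Why: Fluoride-induced cleavage of the aryl silyl ether is driven by the Si–F bond, acetic acid protonates the phenoxide so that the electron-rich 6-hydroxychromene does not meet base and air, and cold and darkness keep C2 from racemising by electrocyclic ring opening.

Compound list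
1 | 2,5-dihydroxybenzaldehyde | O=Cc1cc(O)ccc1O | starting material
2 | 2-hydroxy-5-(triisopropylsilyloxy)benzaldehyde | O=Cc1cc(O[Si](C(C)C)(C(C)C)C(C)C)ccc1O | intermediate
3 | diethyl 2-bromo-2-methylmalonate | CCOC(=O)C(C)(Br)C(=O)OCC | starting material
4 | diethyl 2-[2-formyl-4-(triisopropylsilyloxy)phenoxy]-2-methylmalonate | CCOC(=O)C(C)(Oc1ccc(O[Si](C(C)C)(C(C)C)C(C)C)cc1C=O)C(=O)OCC | intermediate
5 | 2-[2-(hydroxymethyl)-4-(triisopropylsilyloxy)phenoxy]-2-methylpropane-1,3-diol | CC(CO)(CO)Oc1ccc(O[Si](C(C)C)(C(C)C)C(C)C)cc1CO | intermediate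
6 | 2-[2-formyl-4-(triisopropylsilyloxy)phenoxy]-2-methylpropanedial | CC(C=O)(C=O)Oc1ccc(O[Si](C(C)C)(C(C)C)C(C)C)cc1C=O | intermediate
7 | triisopropyl{4-[(3-methylpenta-1,4-dien-3-yl)oxy]-3-vinylphenoxy}silane | C=Cc1cc(O[Si](C(C)C)(C(C)C)C(C)C)ccc1OC(C)(C=C)C=C | intermediate
8 | (S)-2-methyl-2-vinyl-6-(triisopropylsilyloxy)-2H-chromene | C=C[C@@]1(C)C=Cc2cc(O[Si](C(C)C)(C(C)C)C(C)C)ccc2O1 | intermediate
9 | 2,4,4-trimethylcyclohex-2-en-1-one | CC1=CC(C)(C)CCC1=O | starting material
10 | (R)-2,4,4-trimethylcyclohex-2-en-1-ol | CC1=CC(C)(C)CC[C@H]1O | intermediate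
11 | N,N-dimethylacetamide dimethyl acetal | COC(C)(OC)N(C)C | starting material
12 | (R)-N,N-dimethyl-1-[(2,4,4-trimethylcyclohex-2-en-1-yl)oxy]ethen-1-amine (ketene N,O-acetal) | CC1=CC(C)(C)CC[C@H]1OC(=C)N(C)C | intermediate
13 | (S)-N,N-dimethyl-2-(2,6,6-trimethylcyclohex-2-en-1-yl)acetamide | CC1=CCCC(C)(C)[C@@H]1CC(=O)N(C)C | intermediate
14 | (S)-2-(2,6,6-trimethylcyclohex-2-en-1-yl)ethanol | CC1=CCCC(C)(C)[C@@H]1CCO | intermediate
15 | (S)-6-(2-iodoethyl)-1,5,5-trimethylcyclohexene | CC1=CCCC(C)(C)[C@@H]1CCI | intermediate
16 | trimethylsilylacetylene | C#C[Si](C)(C)C | starting material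
17 | (S)-trimethyl[4-(2,6,6-trimethylcyclohex-2-en-1-yl)but-1-yn-1-yl]silane | CC1=CCCC(C)(C)[C@@H]1CCC#C[Si](C)(C)C | intermediate
18 | (S)-6-(but-3-yn-1-yl)-1,5,5-trimethylcyclohexene | CC1=CCCC(C)(C)[C@@H]1CCC#C | intermediate
19 | dimethyl{(E)-2-methyl-4-[(S)-2,6,6-trimethylcyclohex-2-en-1-yl]but-1-en-1-yl}alane | CC1=CCCC(C)(C)[C@@H]1CC/C(C)=C/[Al](C)C | intermediate
20 | (S)-6-[(E)-4-iodo-3-methylbut-3-en-1-yl]-1,5,5-trimethylcyclohexene | CC1=CCCC(C)(C)[C@@H]1CC/C(C)=C/I | intermediate
21 | 9-{2-[(S)-2-methyl-6-(triisopropylsilyloxy)-2H-chromen-2-yl]ethyl}-9-borabicyclo[3.3.1]nonane | C1CC2CCCC(C1)B2CC[C@@]1(C)C=Cc2cc(O[Si](C(C)C)(C(C)C)C(C)C)ccc2O1 | intermediate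
22 | (S)-2-methyl-2-{(E)-4-methyl-6-[(S)-2,6,6-trimethylcyclohex-2-en-1-yl]hex-3-en-1-yl}-6-(triisopropylsilyloxy)-2H-chromene | CC1=CCCC(C)(C)[C@@H]1CC/C(C)=C/CC[C@@]1(C)C=Cc2cc(O[Si](C(C)C)(C(C)C)C(C)C)ccc2O1 | intermediate
23 | (S)-2-methyl-2-{(E)-4-methyl-6-[(S)-2,6,6-trimethylcyclohex-2-en-1-yl]hex-3-en-1-yl}-2H-chromen-6-ol | CC1=CCCC(C)(C)[C@@H]1CC/C(C)=C/CC[C@@]1(C)C=Cc2cc(O)ccc2O1 | target

Total step count: 15.
Longest linear sequence: 9 steps (steps 7 to 15, from 9). The chromene arm needs 8 steps (steps 1 to 6, then 14 and 15).

Steps most likely to fail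

Step 6. Several things may go wrong:
- The catalyst may tell the methyl group from the spectator vinyl group only poorly.
- It may initiate at one of the geminal vinyl groups.
- It may reopen the product ring through Mo=CH2, which erodes the enantiomeric purity.
- It may be killed by protic or phosphorus-containing traces carried over from step 5.

The fallback sets out from 7 and returns at 8. It gives up asymmetric induction in favour of racemic closure followed by separation of the mirror images. Triene 7 is closed with the second-generation Hoveyda–Grubbs catalyst RuCl2(H2IMes)(=CH-C6H4-2-OiPr) in CH2Cl2 at rt, an ordinary chromene-forming ring-closing metathesis. This gives racemic 2-methyl-2-vinyl-6-(triisopropylsilyloxy)-2H-chromene F1. The racemate is resolved by preparative chromatography on a polysaccharide-carbamate chiral stationary phase in the dark. The (S)-enantiomer is 8, and (R)-2-methyl-2-vinyl-6-(triisopropylsilyloxy)-2H-chromene F2 is set aside.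

Step 5. The nucleophilic ylide may cleave a formyl group from the quaternary 1,3-dialdehyde by a retro-Claisen process, or methylenation may stop short of all three aldehydes. The fallback sets out from 2 and returns at 7. It builds the tertiary ether from a five-carbon alcohol that already holds both arms, so no 1,3-dialdehyde is needed and steps 2 to 4 are bypassed as well.
- Bought 3-methylpent-1-en-4-yn-3-ol F3 is converted with (CF3CO)2O and DBU in MeCN at 0 °C into 3-methylpent-1-en-4-yn-3-yl trifluoroacetate F4.
- F4 is used directly for the copper-catalysed propargylic O-alkylation of phenol 2 (CuCl2·2H2O catalytic, DBU, MeCN, 0 °C). This gives racemic 2-[(3-methylpent-1-en-4-yn-3-yl)oxy]-5-(triisopropylsilyloxy)benzaldehyde F5.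
- Semihydrogenation of the alkyne (H2, Pd/CaCO3 poisoned with Pb(OAc)2, quinoline, hexane/EtOAc, rt) removes the stereocentre and gives achiral 2-[(3-methylpenta-1,4-dien-3-yl)oxy]-5-(triisopropylsilyloxy)benzaldehyde F6.
- A single Wittig methylenation of the aromatic aldehyde of F6 (MePPh3Br, KN(SiMe3)2, THF, −78 to 0 °C) gives 7.

Step 8. The sigmatropic shift onto a terminus flanked by the quaternary carbon may be slow. At 140 °C, elimination of the ketene acetal to a cyclohexadiene could then take over, or partial ionisation could blur the chirality transfer. The fallback sets out from 10 and returns at 14. It moves the rearrangement to an ester enolate derivative that reacts far below 140 °C and skips the amide.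
- Alcohol 10 is acetylated (Ac2O, pyridine, DMAP) to (R)-2,4,4-trimethylcyclohex-2-en-1-yl acetate F7.
- Enolisation and silylation (LiN(iPr)2, Me3SiCl/Et3N, THF, −78 °C) give (R)-trimethyl({1-[(2,4,4-trimethylcyclohex-2-en-1-yl)oxy]vinyl}oxy)silane F8.
- On warming to 60 °C, F8 undergoes the Ireland–Claisen rearrangement, again suprafacially, to trimethylsilyl (S)-2-(2,6,6-trimethylcyclohex-2-en-1-yl)acetate F9.
- Aqueous work-up gives (S)-2-(2,6,6-trimethylcyclohex-2-en-1-yl)acetic acid F10.
- LiAlH4 in THF reduces F10 to 14.

Further compounds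
F1 | step 6 | racemic 2-methyl-2-vinyl-6-(triisopropylsilyloxy)-2H-chromene | C=CC1(C)C=Cc2cc(O[Si](C(C)C)(C(C)C)C(C)C)ccc2O1
F2 | step 6 | (R)-2-methyl-2-vinyl-6-(triisopropylsilyloxy)-2H-chromene | C=C[C@]1(C)C=Cc2cc(O[Si](C(C)C)(C(C)C)C(C)C)ccc2O1
F3 | step 5 | 3-methylpent-1-en-4-yn-3-ol (bought, racemic) | C=CC(C)(O)C#C
F4 | step 5 | 3-methylpent-1-en-4-yn-3-yl trifluoroacetate | C=CC(C)(C#C)OC(=O)C(F)(F)F
F5 | step 5 | racemic 2-[(3-methylpent-1-en-4-yn-3-yl)oxy]-5-(triisopropylsilyloxy)benzaldehyde | C=CC(C)(C#C)Oc1ccc(O[Si](C(C)C)(C(C)C)C(C)C)cc1C=O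
F6 | step 5 | 2-[(3-methylpenta-1,4-dien-3-yl)oxy]-5-(triisopropylsilyloxy)benzaldehyde | C=CC(C)(C=C)Oc1ccc(O[Si](C(C)C)(C(C)C)C(C)C)cc1C=O
F7 | step 8 | (R)-2,4,4-trimethylcyclohex-2-en-1-yl acetate | CC1=CC(C)(C)CC[C@H]1OC(C)=O
F8 | step 8 | (R)-trimethyl({1-[(2,4,4-trimethylcyclohex-2-en-1-yl)oxy]vinyl}oxy)silane | CC1=CC(C)(C)CC[C@H]1OC(=C)O[Si](C)(C)C
F9 | step 8 | trimethylsilyl (S)-2-(2,6,6-trimethylcyclohex-2-en-1-yl)acetate | CC1=CCCC(C)(C)[C@@H]1CC(=O)O[Si](C)(C)C
F10 | step 8 | (S)-2-(2,6,6-trimethylcyclohex-2-en-1-yl)acetic acid | CC1=CCCC(C)(C)[C@@H]1CC(=O)O
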